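## Structural features

Compound 20 is a 6-methoxy-2H-chromene-5,8-dione: a p-benzoquinone (C4a, C5–C8, C8a) whose C8a oxygen O1 closes a 2H-pyran (O1, C2, C3=C4, C4a), so that O1 and the C6 methoxy group are para on the quinone. C2 carries a methyl group and a two-carbon tether (Ca on C2, Cb on C1′) that ends at a 1,2,3-trimethylcyclohex-3-ene (C1′ quaternary, C2′ tertiary, C3′=C4′ trisubstituted, C5′ and C6′ methylene). There are three stereocentres: C2 (S), a fully substituted allylic ether carbon; C1′ (S); and C2′ (R), with the C2′ methyl trans to the C1′ methyl and cis to Cb. C1′ and C2′ are neighbours, but C2 lies four bonds from C1′ across a flexible tether, so it gets no help from the ring and needs reagent control. The two groups that differentiate the faces at C1′ (CH3 and CH2CH2R) are almost the same size, so steric or thermodynamic bias (enolate alkylation, epimerisation next to a ketone) cannot be trusted for the C1′/C2′ relationship, and the carbocycle offers no other handle. Fragile elements are the O1–C2 bond (electrocyclic ring opening by light or heat, or ionisation by acid, erases C2), the electrophilic quinone, and the C3′=C4′ alkene, which acid can move to C2′=C3′ with loss of C2′. The real difficulty is therefore the quaternary–tertiary pair C1′/C2′ in a bare cyclohexene, and after it the isolated C2 centre. The key step exploits the fact that C3′–C2′–C1′–Cb=Ca is the retron of a [3,3] shift (C3′ as carboxyl carbon, Cb=Ca as vinyl group) and that C6′–C5′–C4′ is the tail of geraniol: in one sentence, the C1′–C2′ bond and both of its stereocentres are made acyclically by an enantioselective Ireland–Claisen rearrangement of geranyl propanoate, and the ring is closed later through the ester's own prenyl terminus.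

## Logic of the disconnections

**20 ⇒ 18 (through 19).** The C6–OCH3 bond is cut first. O1 makes C5=O a vinylogous ester, so C8=O is the more electron-poor carbonyl and its β-carbon C6 is where an alcohol should add; the para-dialkoxy pattern of 20 is the innate one. Gain: the aromatic building block loses its only desymmetrising substituent and becomes 12. Demand: addition at C6 and not C7, and reoxidation of 19 without acid strong enough to ionise O1–C2.

**18 ⇒ 17.** The C8 oxygen is removed while C5 stays oxygenated. A phenol with a free para position is the standard precursor of a p-quinone. Gain: an aromatic, non-electrophilic chromene for the metathesis step. Demand: para-selective oxidation that leaves both alkenes alone.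

**17 ⇒ 15 (through 16).** Both ring alkenes, C3=C4 and C3′=C4′, are cut. Gain: both rings vanish and all three stereocentres become acyclic. Demand: the catalyst must pair the styrene with the C2 vinyl group and the isopropenyl group with the prenyl terminus (two six-membered rings) and not the cross pairs (seven- and eight-membered rings), and it must engage a 1,1-disubstituted and a trisubstituted olefin.

**15 ⇒ 13 (through 14).** The two terminal CH2 groups (on C4 and on C3′) are cut back to an aryl aldehyde and a methyl ketone. Gain: carbonyl groups that come directly from 12 and from the carboxyl carbon of the key-step product. Demand: methylenation without enolisation towards C2′.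

**13 ⇒ 11 + 12.** The O1–C2 bond is cut; this is where C2 is created. Because C2 is remote from the other centres, it is set by a chiral catalyst acting on an allyl unit of defined geometry. Gain: the arene is split off as a symmetric diphenol. Demand: attack at the more substituted allyl terminus, face selection by the ligand, and one O-alkylation only.

**11 ⇒ 10 ⇒ 9.** The carbonate goes back to the allylic alcohol, and the C3′–CH3 bond is cut to an N-methoxy-N-methylamide. Reason: the amide survives hydroboration where a ketone would not. Demand: a single methyl addition with C2′ untouched.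

**9 ⇒ 4 + 7 (through 8).** The Ca–C2 bond (sp3–sp2) is cut. The vinyl group that the key step leaves on C1′ is exactly Cb=Ca, so it is used as it stands. Gain: convergence; C2, its methyl and C3 arrive as one four-carbon unit. Demand: hydroboration of the vinyl group only, and retention of the Z geometry in the coupling.

**7 ⇒ 5 (through 6).** The C–I and C–H bonds across the alkyne are cut. Demand: anti addition with the metal at C3.

**4 ⇒ 3.** The amide C–N bond is cut. Demand: activation of a hindered acid without epimerising its α-carbon.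

**3 ⇒ 1 (through 2).** The C2–C3 bond of 3 (C2′–C1′ of 20) is cut and the allylic C–O bond restored. Gain: the quaternary centre, its tertiary neighbour, the vinyl handle and the future ring carbons C4′–C6′ all trace back to one achiral ester. Demand: Z(O) enolate geometry, a chair transition state, and facial control by a chiral boron ligand.

## Other disconnections considered

**Alternative 1:** Cut O1–C2 and C4–C4a together. This is the usual chromene synthesis and the first plan that comes to mind. Forward key step: amine-promoted condensation of the tetraoxygenated phenol A2 with the enal A1 (C-alkylation, dehydration to a vinyl quinone methide, oxa-6π ring closure) to the chromene hydroquinone A3, then oxidation to 20. Grounds against it: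
- In the ring-opened dienone C2 is sp2, and the ring closes four bonds from the nearest stereocentre without a chiral catalyst, so A3 must be expected as both C2 epimers; these are remote diastereomers and hard to separate.
- A2 has phenolic oxygens on both sides of the reacting carbon (the future O1 and the C5 oxygen), so the pyran can close in two directions.
- A1 still contains the whole C1′/C2′ problem.

The plan postpones every difficulty and solves none.

**Alternative 2:** Cut C1′–C2′ and C5′–C6′. Forward key step: a Lewis-acid-catalysed enantioselective Diels–Alder reaction of the diene A4 with A5 to the aldehyde A6, whose formyl carbon becomes Cb. Grounds against it: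
- A4 carries a 1-methyl and a 2-methyl group on the same diene terminus. Their effects on the terminal orbital coefficients oppose each other, so the required orientation (C2′ bonded to the α-carbon of A5) is not assured.
- The required relative configuration needs the formyl group endo, whereas α-methyl enals have a weak or reversed endo preference.
- A6 must still be homologated by one carbon at a neopentyl position.

In the chosen plan the regiochemistry is fixed by connectivity and the relative configuration by olefin and enolate geometry in a chair.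

**Alternative 3:** Dearomatisation: cut the C1′–CH3 bond on an aromatic ring. Forward key step: Birch reductive methylation of the chiral benzamide A7 to the cyclohexadiene A8. This would be followed by enol-ether hydrolysis, hydrogenation of C5′=C6′, conversion of the C3′ ketone into the methyl-bearing alkene through an enol triflate, and reduction of the amide to Cb. Grounds against it:
- The step should set C1′ well, but C2′ would then rest on a protonation or equilibration next to the C3′ ketone, whose bias is only the small difference between a methyl and a carbonyl substituent on C1′.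
- The ring needs four further adjustments.
- A hindered tertiary amide has to be cleaved.

It is longer, and weaker exactly at the C1′/C2′ relationship.

Key step: step 1

Assumption: the sense of induction of the chiral boron controller (step 1) is taken from the parent crotyl case; the enantiomer written, (R,R), is the one assumed to give the drawn configuration, and the mirror-image reagent would be used if the sense were the opposite. Step 7 is written for the enantiomer of the chiral diphosphine that delivers 13.

## Route

Step 1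
Reactants: 1 geranyl propanoate [(2E)-3,7-dimethylocta-2,6-dien-1-yl propanoate]
Product: 3 (2R,3S)-3-ethenyl-2,3,7-trimethyloct-6-enoic acid, via boron ketene acetal 2 (not isolated)
Conditions: (4R,5R)-2-bromo-4,5-diphenyl-1,3-bis[3,5-bis(trifluoromethyl)benzenesulfonyl]-1,3,2-diazaborolidine (1.2 equiv), i-Pr2NEt, CH2Cl2, −78 °C; then −20 → 4 °C; aq. work-up
Reagents that add atoms: none
Why: Enantioselective Ireland–Claisen (ester-enolate Claisen) rearrangement; the closest known type is the rearrangement of crotyl and geranyl-type esters mediated by this class of chiral diazaborolidine. The bromoborane binds the ester carbonyl and i-Pr2NEt removes an α-proton to give the Z(O) boron ketene acetal 2 (CH3 cis to O–B). On warming, 2 should undergo a concerted suprafacial [3,3] shift through a chair: the σ-bond between the α-carbon and C3 of the geranyl unit (C2′–C1′ of 20) forms as the allylic C–O bond breaks, and the alkene moves to the terminus to become the Cb=Ca vinyl group. No ring is closed; the step is an acyclic C–C bond formation whose product already holds every carbon of the cyclohexene except the C3′ methyl. C3 of 3 (C1′) is controlled by the (E)-alkene of 1, which places its methyl pseudo-axial and the homoprenyl chain pseudo-equatorial in the chair. C2 of 3 (C2′) is controlled by the enolate geometry, which places the α-methyl pseudo-equatorial; together these give the (2R*,3S*) relationship, that is, the C2′ methyl trans to the C1′ methyl. The absolute sense comes from the C2-symmetric bis-sulfonamide on boron, which makes the two mirror-image chairs diastereomeric. The step needs Z(O) over E(O) enolisation (hindered amine in CH2Cl2), chair over boat (acyclic substrate with no forcing substituent) and one chair over its mirror image (controller); geometrically pure 1 is commercial.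

Step 2
Reactants: 3 (2R,3S)-3-ethenyl-2,3,7-trimethyloct-6-enoic acid
Product: 4 (2R,3S)-3-ethenyl-N-methoxy-N,2,3,7-tetramethyloct-6-enamide
Conditions: MeNH(OMe)·HCl, EDC·HCl, HOBt (cat.), i-Pr2NEt, CH2Cl2, 0 °C → rt
Reagents that add atoms: N,O-dimethylhydroxylamine hydrochloride (CNOC.Cl)
Why: Carbodiimide amidation through the HOBt ester; no ketene is formed, so the α-centre should be kept. The N-methoxy-N-methylamide survives hydroboration and later accepts exactly one methyl group.

Step 3
Reactants: 5 but-2-yn-1-ol
Product: 7 (2Z)-3-iodobut-2-en-1-ol, via cyclic alkenylalanate 6 (not isolated)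
Conditions: Red-Al, THF, 0 °C → rt; then I2, THF, −78 → 0 °C
Reagents that add atoms: iodine (II)
Why: Hydroxyl-directed trans-hydroalumination of a propargylic alcohol places aluminium at C3 inside the five-membered alanate 6; iodinolysis with retention should give the (Z)-vinyl iodide (I cis to CH2OH).

Step 4
Reactants: 4 (2R,3S)-3-ethenyl-N-methoxy-N,2,3,7-tetramethyloct-6-enamide; 7 (2Z)-3-iodobut-2-en-1-ol
Product: 9 (2R,3S,6Z)-8-hydroxy-N-methoxy-N,2,3,6-tetramethyl-3-(4-methylpent-3-en-1-yl)oct-6-enamide, via B-alkyl-9-BBN adduct 8 (not isolated)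
Conditions: 9-BBN-H, THF, rt; then 7, PdCl2(dppf) (5 mol %), AsPh3, Cs2CO3, DMF/H2O, rt
Reagents that add atoms: none
Why: 9-BBN should hydroborate only the monosubstituted vinyl group, anti-Markovnikov; the trisubstituted alkene and the amide are inert at rt. B-alkyl Suzuki–Miyaura coupling proceeds with retention of the vinyl iodide geometry and forms the Ca–C2 bond as a (Z)-trisubstituted allylic alcohol; no stereocentre is made or touched.

Step 5
Reactants: 9 (2R,3S,6Z)-8-hydroxy-N-methoxy-N,2,3,6-tetramethyl-3-(4-methylpent-3-en-1-yl)oct-6-enamide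
Product: 10 (3R,4S,7Z)-9-hydroxy-3,4,7-trimethyl-4-(4-methylpent-3-en-1-yl)non-7-en-2-one
Conditions: MeMgBr (3.5 equiv), THF, 0 °C; aq. NH4Cl
Reagents that add atoms: methylmagnesium bromide (C[Mg]Br)
Why: Ketone synthesis from an N-methoxy-N-methylamide; the chelated tetrahedral adduct stops at mono-addition and releases the ketone only on work-up, so C2′ should not epimerise. One equivalent is consumed by the hydroxyl group.

Step 6
Reactants: 10 (3R,4S,7Z)-9-hydroxy-3,4,7-trimethyl-4-(4-methylpent-3-en-1-yl)non-7-en-2-one
Product: 11 methyl (2Z,6S,7R)-3,6,7-trimethyl-6-(4-methylpent-3-en-1-yl)-8-oxonon-2-en-1-yl carbonate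
Conditions: ClCO2Me, pyridine, CH2Cl2, 0 °C
Reagents that add atoms: methyl chloroformate (COC(=O)Cl)
Why: Acylation of the primary allylic alcohol; the carbonate is the ionising group for step 7 and generates its own base (methoxide) there.

Step 7
Reactants: 11 methyl (2Z,6S,7R)-3,6,7-trimethyl-6-(4-methylpent-3-en-1-yl)-8-oxonon-2-en-1-yl carbonate; 12 2,6-dihydroxybenzaldehyde
Product: 13 2-hydroxy-6-{[(3S,6S,7R)-3,6,7-trimethyl-6-(4-methylpent-3-en-1-yl)-8-oxonon-1-en-3-yl]oxy}benzaldehyde
Conditions: 12 (2 equiv), Pd2(dba)3·CHCl3 (2.5 mol %), N,N′-(trans-cyclohexane-1,2-diyl)bis[2-(diphenylphosphanyl)benzamide] (7.5 mol %, enantiomer chosen for the required C2 configuration), CH2Cl2, rt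
Reagents that add atoms: none
Why: Pd-catalysed asymmetric allylic O-alkylation (Tsuji–Trost type), known for phenols with geranyl- and neryl-type carbonates: ionisation gives a 1,1-disubstituted π-allyl, and with this diphosphine the phenol should attack the more substituted terminus to give the branched tertiary aryl ether. C2 is set by the ligand's choice between the π-allyl faces, the (Z)-geometry of 11 defining which substituent is anti. The two OH groups of 12 are equivalent; after one alkylation the remaining OH is hydrogen-bonded to the aldehyde and hindered, which should disfavour a second alkylation.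

Step 8
Reactants: 13 2-hydroxy-6-{[(3S,6S,7R)-3,6,7-trimethyl-6-(4-methylpent-3-en-1-yl)-8-oxonon-1-en-3-yl]oxy}benzaldehyde
Product: 15 2-ethenyl-3-{[(3S,6S,7S)-3,6,7,8-tetramethyl-6-(4-methylpent-3-en-1-yl)nona-1,8-dien-3-yl]oxy}phenol, via styrenyl ketone 14 (not isolated)
Conditions: Ph3PCH3Br, KOt-Bu (6 equiv each), THF, 0 °C → rt
Reagents that add atoms: methyltriphenylphosphonium bromide (C[P+](c1ccccc1)(c1ccccc1)c1ccccc1.[Br-])
Why: Wittig methylenation of both carbonyl groups, the aldehyde first (14) and then the ketone. The ether carbon has no α-hydrogen, and enolisation of the ketone towards C2′ is disfavoured by the adjacent quaternary C1′ (the methyl side enolises harmlessly). The descriptor at the former C7 changes from R to S only because the CIP ranking changes.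

Step 9
Reactants: 15 2-ethenyl-3-{[(3S,6S,7S)-3,6,7,8-tetramethyl-6-(4-methylpent-3-en-1-yl)nona-1,8-dien-3-yl]oxy}phenol
Product: 17 (2S)-2-methyl-2-{2-[(1S,2R)-1,2,3-trimethylcyclohex-3-en-1-yl]ethyl}-2H-chromen-5-ol, via chromene triene 16 (not isolated)
Conditions: Grubbs II (5 mol %), toluene (2 mM), 40 °C; then Hoveyda–Grubbs II (5 mol %), 80 °C; dark
Reagents that add atoms: none
Why: Double ring-closing metathesis. The styrene and the C2 vinyl group (two monosubstituted olefins, six-membered ring) should close first to give 16 and ethene; the ruthenium methylidene then cleaves the prenyl terminus (loss of 2-methylpropene), and the resulting alkylidene closes onto the isopropenyl group, helped by the quaternary C1′, to give the trisubstituted cyclohexene. No stereocentre is touched.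

Step 10
Reactants: 17 (2S)-2-methyl-2-{2-[(1S,2R)-1,2,3-trimethylcyclohex-3-en-1-yl]ethyl}-2H-chromen-5-ol
Product: 18 (2S)-2-methyl-2-{2-[(1S,2R)-1,2,3-trimethylcyclohex-3-en-1-yl]ethyl}-2H-chromene-5,8-dione
Conditions: Fremy's salt (2.5 equiv), KH2PO4 buffer, acetone/H2O, 0 °C → rt, dark
Reagents that add atoms: potassium nitrosodisulfonate ([K+].[K+].[O]N(S(=O)(=O)[O-])S(=O)(=O)[O-])
Why: Teuber oxidation: a phenol with a free para position (C8) gives the p-quinone under neutral, buffered radical conditions that should leave the chromene and the trisubstituted alkene alone.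

Step 11
Reactants: 18 (2S)-2-methyl-2-{2-[(1S,2R)-1,2,3-trimethylcyclohex-3-en-1-yl]ethyl}-2H-chromene-5,8-dione
Product: 20 (2S)-6-methoxy-2-methyl-2-{2-[(1S,2R)-1,2,3-trimethylcyclohex-3-en-1-yl]ethyl}-2H-chromene-5,8-dione, via methoxyhydroquinone 19 (not isolated)
Conditions: ZnCl2, MeOH, O2 (1 atm), rt, dark
Reagents that add atoms: methanol (CO)
Why: Lewis-acid-promoted conjugate addition of methanol to a quinone, then reoxidation of the hydroquinone 19 (the classical alkoxylation of quinones). O1 makes C5=O a vinylogous ester, so C8=O activates its β-carbon C6, which should give the para-dialkoxy pattern of 20. The mild Lewis acid in methanol and the exclusion of light are chosen to keep the O1–C2 bond, and with it C2, intact.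

## Compound list

1 | geranyl propanoate, (2E)-3,7-dimethylocta-2,6-dien-1-yl propanoate | CCC(=O)OC/C=C(\C)CCC=C(C)C | starting material
2 | Z(O) boron ketene acetal of 1 (CH3 cis to O–B) on the (4R,5R)-4,5-diphenyl-1,3-bis[3,5-bis(trifluoromethyl)benzenesulfonyl]-1,3,2-diazaborolidine | C/C=C(\OB1N(S(=O)(=O)c2cc(cc(c2)C(F)(F)F)C(F)(F)F)[C@H](c2ccccc2)[C@@H](c2ccccc2)N1S(=O)(=O)c1cc(cc(c1)C(F)(F)F)C(F)(F)F)OC/C=C(\C)CCC=C(C)C | intermediate
3 | (2R,3S)-3-ethenyl-2,3,7-trimethyloct-6-enoic acid | C=C[C@](C)(CCC=C(C)C)[C@@H](C)C(=O)O | intermediate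
4 | (2R,3S)-3-ethenyl-N-methoxy-N,2,3,7-tetramethyloct-6-enamide | C=C[C@](C)(CCC=C(C)C)[C@@H](C)C(=O)N(C)OC | intermediate
5 | but-2-yn-1-ol | CC#CCO | starting material
6 | sodium 2,2-bis(2-methoxyethoxy)-3-methyl-2,5-dihydro-1,2-oxaaluminol-2-uide (cyclic alkenylalanate) | CC1=CCO[Al-]1(OCCOC)OCCOC.[Na+] | intermediate
7 | (2Z)-3-iodobut-2-en-1-ol | C/C(I)=C/CO | intermediate
8 | (2R,3R)-3-[2-(9-borabicyclo[3.3.1]nonan-9-yl)ethyl]-N-methoxy-N,2,3,7-tetramethyloct-6-enamide | C1CCC2CCCC1B2CC[C@](C)(CCC=C(C)C)[C@@H](C)C(=O)N(C)OC | intermediate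
9 | (2R,3S,6Z)-8-hydroxy-N-methoxy-N,2,3,6-tetramethyl-3-(4-methylpent-3-en-1-yl)oct-6-enamide | OC/C=C(/C)CC[C@](C)(CCC=C(C)C)[C@@H](C)C(=O)N(C)OC | intermediate
10 | (3R,4S,7Z)-9-hydroxy-3,4,7-trimethyl-4-(4-methylpent-3-en-1-yl)non-7-en-2-one | OC/C=C(/C)CC[C@](C)(CCC=C(C)C)[C@@H](C)C(C)=O | intermediate
11 | methyl (2Z,6S,7R)-3,6,7-trimethyl-6-(4-methylpent-3-en-1-yl)-8-oxonon-2-en-1-yl carbonate | COC(=O)OC/C=C(/C)CC[C@](C)(CCC=C(C)C)[C@@H](C)C(C)=O | intermediate
12 | 2,6-dihydroxybenzaldehyde | O=Cc1c(O)cccc1O | starting material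
13 | 2-hydroxy-6-{[(3S,6S,7R)-3,6,7-trimethyl-6-(4-methylpent-3-en-1-yl)-8-oxonon-1-en-3-yl]oxy}benzaldehyde | C=C[C@@](C)(Oc1cccc(O)c1C=O)CC[C@](C)(CCC=C(C)C)[C@@H](C)C(C)=O | intermediate
14 | 2-ethenyl-3-{[(3S,6S,7R)-3,6,7-trimethyl-6-(4-methylpent-3-en-1-yl)-8-oxonon-1-en-3-yl]oxy}phenol | C=C[C@@](C)(Oc1cccc(O)c1C=C)CC[C@](C)(CCC=C(C)C)[C@@H](C)C(C)=O | intermediate
15 | 2-ethenyl-3-{[(3S,6S,7S)-3,6,7,8-tetramethyl-6-(4-methylpent-3-en-1-yl)nona-1,8-dien-3-yl]oxy}phenol | C=C[C@@](C)(Oc1cccc(O)c1C=C)CC[C@](C)(CCC=C(C)C)[C@@H](C)C(C)=C | intermediate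
16 | (2S)-2-methyl-2-[(3S,4S)-3,4,5-trimethyl-3-(4-methylpent-3-en-1-yl)hex-5-en-1-yl]-2H-chromen-5-ol | Oc1cccc2c1C=C[C@](C)(CC[C@](C)(CCC=C(C)C)[C@@H](C)C(C)=C)O2 | intermediate
17 | (2S)-2-methyl-2-{2-[(1S,2R)-1,2,3-trimethylcyclohex-3-en-1-yl]ethyl}-2H-chromen-5-ol | Oc1cccc2c1C=C[C@](C)(CC[C@]3(C)CCC=C(C)[C@@H]3C)O2 | intermediate
18 | (2S)-2-methyl-2-{2-[(1S,2R)-1,2,3-trimethylcyclohex-3-en-1-yl]ethyl}-2H-chromene-5,8-dione | O=C1C=CC(=O)C2=C1C=C[C@](C)(CC[C@]3(C)CCC=C(C)[C@@H]3C)O2 | intermediate
19 | (2S)-6-methoxy-2-methyl-2-{2-[(1S,2R)-1,2,3-trimethylcyclohex-3-en-1-yl]ethyl}-2H-chromene-5,8-diol | COc1cc(O)c2c(C=C[C@](C)(CC[C@]3(C)CCC=C(C)[C@@H]3C)O2)c1O | intermediate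
20 | (2S)-6-methoxy-2-methyl-2-{2-[(1S,2R)-1,2,3-trimethylcyclohex-3-en-1-yl]ethyl}-2H-chromene-5,8-dione | COC1=CC(=O)C2=C(C=C[C@](C)(CC[C@]3(C)CCC=C(C)[C@@H]3C)O2)C1=O | target

## Step count and least certain steps

Total: 11 steps. Longest linear sequence: 10 steps (steps 1, 2, 4–11); step 3 is a one-step side branch.

**Step 1 (key step).** Most likely failure: incomplete control of the enolate geometry, which would put the C2′ epimer into the product, or weak discrimination between the two mirror-image chairs because the γ,γ-disubstituted allyl terminus is hindered and rearranges slowly at low temperature. Fallback, setting out from 1 and coming back at 3: an achiral Ireland–Claisen rearrangement (LDA, THF/DMPU, TMSCl, −78 °C → rt; this medium gives the Z(O) silyl ketene acetal, so the same chair gives the same relative configuration) should give racemic (2R*,3S*)-3-ethenyl-2,3,7-trimethyloct-6-enoic acid F1. Crystallisation with the appropriate enantiomer of 1-phenylethylamine should give, as the less soluble salt, 1-phenylethylammonium (2R,3S)-3-ethenyl-2,3,7-trimethyloct-6-enoate F2, and acidification releases 3.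

**Step 7.** Most likely failure: attack of the phenol at the unsubstituted allyl terminus, or insufficient face selection. The latter is serious because the C2 epimers are remote diastereomers and would be hard to separate. A second O-alkylation of 12 is a lesser risk. Fallback, setting out from 10 and coming back at 15, in which C2 is fixed by an epoxide:
- Sharpless epoxidation of 10 (Ti(Oi-Pr)4, L-(+)-diethyl tartrate, t-BuOOH) should give the epoxy alcohol (3R,4S)-6-[(2R,3S)-3-(hydroxymethyl)-2-methyloxiran-2-yl]-3,4-dimethyl-4-(4-methylpent-3-en-1-yl)hexan-2-one F3.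
- Ti(Oi-Pr)4-assisted opening of F3 by 12 at the tertiary epoxide carbon with inversion should give the diol 2-{[(2S,3S,6S,7R)-1,2-dihydroxy-3,6,7-trimethyl-6-(4-methylpent-3-en-1-yl)-8-oxononan-3-yl]oxy}-6-hydroxybenzaldehyde F4.
- Periodate cleavage gives the aldehyde 2-{[(2S,5S,6R)-2,5,6-trimethyl-5-(4-methylpent-3-en-1-yl)-1,7-dioxooctan-2-yl]oxy}-6-hydroxybenzaldehyde F5.
- Threefold Wittig methylenation of F5 gives 15.

**Step 9.** Most likely failure: stalling after the first ring closure, because the remaining olefin pair (1,1-disubstituted and trisubstituted) initiates slowly, with oligomerisation or a seven-membered cross closure as side paths. Fallback, setting out from 3 and coming back at 17, in which the cyclohexene is closed by carbonyl coupling before the chain is built: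
- MeLi on 3 gives the methyl ketone (3R,4S)-4-ethenyl-3,4,8-trimethylnon-7-en-2-one F6.
- Ozonolysis of the trisubstituted alkene only (O3 to an indicator end point, then Me2S) gives the keto aldehyde (4S,5R)-4-ethenyl-4,5-dimethyl-6-oxoheptanal F7.
- Intramolecular McMurry coupling (TiCl3, Zn–Cu, DME) gives (5S,6S)-5-ethenyl-1,5,6-trimethylcyclohex-1-ene F8.
- Hydroboration and Suzuki–Miyaura coupling with 7, as in step 4, give (2Z)-3-methyl-5-[(1S,2R)-1,2,3-trimethylcyclohex-3-en-1-yl]pent-2-en-1-ol F9.
- Acylation gives methyl (2Z)-3-methyl-5-[(1S,2R)-1,2,3-trimethylcyclohex-3-en-1-yl]pent-2-en-1-yl carbonate F10.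
- Pd-catalysed O-alkylation of 12, as in step 7, gives 2-hydroxy-6-({(3S)-3-methyl-5-[(1S,2R)-1,2,3-trimethylcyclohex-3-en-1-yl]pent-1-en-3-yl}oxy)benzaldehyde F11.
- Wittig methylenation gives 2-ethenyl-3-({(3S)-3-methyl-5-[(1S,2R)-1,2,3-trimethylcyclohex-3-en-1-yl]pent-1-en-3-yl}oxy)phenol F12.
- A single ring-closing metathesis of the styrene and vinyl pair gives 17.

**Step 11.** Most likely failure: competing addition at C7 or 1,6-addition along the C3=C4 dienone, ionisation of O1–C2 by the Lewis acid with erosion of C2, or incomplete reoxidation. Fallback, setting out from 11 and coming back at 20, in which the methoxy group is carried from the start: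
- Pd-catalysed O-alkylation of commercial 3-bromo-2-hydroxy-5-methoxybenzaldehyde with 11 (conditions of step 7) should give 3-bromo-5-methoxy-2-{[(3S,6S,7R)-3,6,7-trimethyl-6-(4-methylpent-3-en-1-yl)-8-oxonon-1-en-3-yl]oxy}benzaldehyde F13.
- Double Wittig methylenation gives 1-bromo-3-ethenyl-5-methoxy-2-{[(3S,6S,7S)-3,6,7,8-tetramethyl-6-(4-methylpent-3-en-1-yl)nona-1,8-dien-3-yl]oxy}benzene F14.
- Double ring-closing metathesis gives (2S)-8-bromo-6-methoxy-2-methyl-2-{2-[(1S,2R)-1,2,3-trimethylcyclohex-3-en-1-yl]ethyl}-2H-chromene F15.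
- Bromine–lithium exchange, borylation and oxidation (t-BuLi, B(OMe)3, then H2O2/NaOH) give (2S)-6-methoxy-2-methyl-2-{2-[(1S,2R)-1,2,3-trimethylcyclohex-3-en-1-yl]ethyl}-2H-chromen-8-ol F16.
- Fremy's salt oxidises F16 at the free para position C5 to give 20.

## Further compounds

F1 | step 1 | racemic (2R*,3S*)-3-ethenyl-2,3,7-trimethyloct-6-enoic acid | C=C[C@](C)(CCC=C(C)C)[C@@H](C)C(=O)O.C=C[C@@](C)(CCC=C(C)C)[C@H](C)C(=O)O
F2 | step 1 | 1-phenylethylammonium (2R,3S)-3-ethenyl-2,3,7-trimethyloct-6-enoate (amine as a single enantiomer, its stereochemistry not shown) | C=C[C@](C)(CCC=C(C)C)[C@@H](C)C(=O)[O-].CC([NH3+])c1ccccc1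
F3 | step 7 | (3R,4S)-6-[(2R,3S)-3-(hydroxymethyl)-2-methyloxiran-2-yl]-3,4-dimethyl-4-(4-methylpent-3-en-1-yl)hexan-2-one | OC[C@@H]1O[C@]1(C)CC[C@](C)(CCC=C(C)C)[C@@H](C)C(C)=O
F4 | step 7 | 2-{[(2S,3S,6S,7R)-1,2-dihydroxy-3,6,7-trimethyl-6-(4-methylpent-3-en-1-yl)-8-oxononan-3-yl]oxy}-6-hydroxybenzaldehyde | OC[C@H](O)[C@@](C)(Oc1cccc(O)c1C=O)CC[C@](C)(CCC=C(C)C)[C@@H](C)C(C)=O
F5 | step 7 | 2-{[(2S,5S,6R)-2,5,6-trimethyl-5-(4-methylpent-3-en-1-yl)-1,7-dioxooctan-2-yl]oxy}-6-hydroxybenzaldehyde | O=C[C@@](C)(Oc1cccc(O)c1C=O)CC[C@](C)(CCC=C(C)C)[C@@H](C)C(C)=O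
F6 | step 9 | (3R,4S)-4-ethenyl-3,4,8-trimethylnon-7-en-2-one | C=C[C@](C)(CCC=C(C)C)[C@@H](C)C(C)=O
F7 | step 9 | (4S,5R)-4-ethenyl-4,5-dimethyl-6-oxoheptanal | C=C[C@](C)(CCC=O)[C@@H](C)C(C)=O
F8 | step 9 | (5S,6S)-5-ethenyl-1,5,6-trimethylcyclohex-1-ene | C=C[C@]1(C)CCC=C(C)[C@@H]1C
F9 | step 9 | (2Z)-3-methyl-5-[(1S,2R)-1,2,3-trimethylcyclohex-3-en-1-yl]pent-2-en-1-ol | OC/C=C(/C)CC[C@]1(C)CCC=C(C)[C@@H]1C
F10 | step 9 | methyl (2Z)-3-methyl-5-[(1S,2R)-1,2,3-trimethylcyclohex-3-en-1-yl]pent-2-en-1-yl carbonate | COC(=O)OC/C=C(/C)CC[C@]1(C)CCC=C(C)[C@@H]1C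
F11 | step 9 | 2-hydroxy-6-({(3S)-3-methyl-5-[(1S,2R)-1,2,3-trimethylcyclohex-3-en-1-yl]pent-1-en-3-yl}oxy)benzaldehyde | C=C[C@@](C)(Oc1cccc(O)c1C=O)CC[C@]1(C)CCC=C(C)[C@@H]1C
F12 | step 9 | 2-ethenyl-3-({(3S)-3-methyl-5-[(1S,2R)-1,2,3-trimethylcyclohex-3-en-1-yl]pent-1-en-3-yl}oxy)phenol | C=C[C@@](C)(Oc1cccc(O)c1C=C)CC[C@]1(C)CCC=C(C)[C@@H]1C
F13 | step 11 | 3-bromo-5-methoxy-2-{[(3S,6S,7R)-3,6,7-trimethyl-6-(4-methylpent-3-en-1-yl)-8-oxonon-1-en-3-yl]oxy}benzaldehyde | C=C[C@@](C)(Oc1c(Br)cc(OC)cc1C=O)CC[C@](C)(CCC=C(C)C)[C@@H](C)C(C)=O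
F14 | step 11 | 1-bromo-3-ethenyl-5-methoxy-2-{[(3S,6S,7S)-3,6,7,8-tetramethyl-6-(4-methylpent-3-en-1-yl)nona-1,8-dien-3-yl]oxy}benzene | C=C[C@@](C)(Oc1c(Br)cc(OC)cc1C=C)CC[C@](C)(CCC=C(C)C)[C@@H](C)C(C)=C
F15 | step 11 | (2S)-8-bromo-6-methoxy-2-methyl-2-{2-[(1S,2R)-1,2,3-trimethylcyclohex-3-en-1-yl]ethyl}-2H-chromene | COc1cc(Br)c2c(C=C[C@](C)(CC[C@]3(C)CCC=C(C)[C@@H]3C)O2)c1
F16 | step 11 | (2S)-6-methoxy-2-methyl-2-{2-[(1S,2R)-1,2,3-trimethylcyclohex-3-en-1-yl]ethyl}-2H-chromen-8-ol | COc1cc(O)c2c(C=C[C@](C)(CC[C@]3(C)CCC=C(C)[C@@H]3C)O2)c1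
A1 | alternative 1 | (2E)-3-methyl-5-[(1S,2R)-1,2,3-trimethylcyclohex-3-en-1-yl]pent-2-enal | O=C/C=C(\C)CC[C@]1(C)CCC=C(C)[C@@H]1C
A2 | alternative 1 | 5-methoxybenzene-1,2,4-triol | COc1cc(O)c(O)cc1O
A3 | alternative 1 | 6-methoxy-2-methyl-2-{2-[(1S,2R)-1,2,3-trimethylcyclohex-3-en-1-yl]ethyl}-2H-chromene-5,8-diol, both C2 epimers | COc1cc(O)c2OC(C)(CC[C@]3(C)CCC=C(C)[C@@H]3C)C=Cc2c1O
A4 | alternative 2 | (3E)-3-methylpenta-1,3-diene | C=C/C(C)=C/C
A5 | alternative 2 | 2-methylprop-2-enal | CC(=C)C=O
A6 | alternative 2 | (1R,2S)-1,2,3-trimethylcyclohex-3-ene-1-carbaldehyde | O=C[C@]1(C)CCC=C(C)[C@@H]1C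
A7 | alternative 3 | (3-methoxy-2-methylphenyl)[(2R)-2-(methoxymethyl)pyrrolidin-1-yl]methanone | COC[C@H]1CCCN1C(=O)c1cccc(OC)c1C
A8 | alternative 3 | [(1R)-3-methoxy-1,2-dimethylcyclohexa-2,5-dien-1-yl][(2R)-2-(methoxymethyl)pyrrolidin-1-yl]methanone | COC[C@H]1CCCN1C(=O)[C@]1(C)C=CCC(OC)=C1C
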